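The C3/C5 syn-diacetate sits in an unbranched chain, C3–C7, built from alternating CH(O) and CH2 carbons with no α-substituent. This is the pattern made by 2-deoxyribose-5-phosphate aldolase (DERA, a class I aldolase). Everything rests on cutting C3–C4 and C5–C6 together. In one operation DERA adds two acetaldehyde units in sequence to achiral 3-(4-hydroxy-3-methoxyphenyl)propanal, sets both carbinol centres under enzyme control and halts as a six-membered lactol. Its masked aldehyde (C7) then accepts C8–C12 by Wittig olefination, and hydrogenation and phenol-sparing acetylation finish the route. The precursor of the key step has no stereocentre and no protecting group.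

Key step: step 2

Remark: target numbering is used throughout (C1 = benzylic CH2, C3 and C5 = acetoxy carbons, C12 = terminal CH3). The SMILES reads as (3R,5S), the syn-1,3-diol series. The DERA is taken as a purchasable biocatalyst.

Step 1
Reactants: 1 (E)-coniferaldehyde
Product: 2 3-(4-hydroxy-3-methoxyphenyl)propanal
Conditions: H2 (1 atm), 5% Pd/C, EtOAc, rt, stopped after one equivalent of H2
Reagents that add atoms: none
Why: Chemoselective heterogeneous hydrogenation, in which Pd/C saturates the conjugated C=C of a cinnamaldehyde much faster than it reduces the aldehyde, with no stereocentre formed.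

Step 2
Reactants: 2 3-(4-hydroxy-3-methoxyphenyl)propanal; 3 acetaldehyde (two molecules incorporated)
Product: 6 (4R,6R)-6-[2-(4-hydroxy-3-methoxyphenyl)ethyl]oxane-2,4-diol (anomeric mixture), via mono-aldol aldehyde 4 (not isolated), via open-chain bis-aldol aldehyde 5 (not isolated)
Conditions: DERA (chosen from a panel for (4R,6R)-6, acetaldehyde-tolerant, cell-free extract), 3 (2.5 equiv, slow feed), 0.1 M triethanolamine buffer pH 7.5, 10% v/v DMSO, 25 °C
Reagents that add atoms: acetaldehyde (compound 3, two molecules), CC=O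
Why: Class I aldolase mechanism: the active-site lysine condenses with 3 to an enamine that adds to the carbonyl of 2 (bond C3–C4), hydrolysis of the iminium releases 4, and 4 returns as acceptor for a second lysine-bound enamine (bond C5–C6) to give 5. The closest known reaction type is the DERA-catalysed sequential aldol of two acetaldehydes with non-phosphorylated, α-unbranched acceptors (chloroacetaldehyde, 3-azidopropanal, N-protected 3-aminopropanals), of which 2 is the 3-aryl member. The one ring closes without the enzyme by 6-exo-trig hemiacetalisation of the hydroxyl on target C3 onto the C7 aldehyde of 5, which drains both reversible aldol equilibria and masks the aldehyde against a third addition. Both stereocentres are catalyst-controlled: the active site exposes the same face of each acceptor carbonyl to the enamine, with that face set by the choice of enzyme, so that 4 should be 3R and 5 should be (3R,5R), the syn-diol that corresponds to 3R,5S in the target because only the CIP ranking at C5 changes once C7 is no longer a carbonyl. The step needs donor/acceptor discrimination and cross- over self-aldol selectivity: 2 is too large for the donor site and can act only as acceptor, its CH2CH2 spacer leaves the carbonyl α-unbranched and holds the arene away from the catalytic lysine, the free phenol gives solubility in buffer, and slow feeding of 3 keeps its self-trimerisation and the inactivation of the enzyme down.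

Step 3
Reactants: 6 (4R,6R)-6-[2-(4-hydroxy-3-methoxyphenyl)ethyl]oxane-2,4-diol; 7 pentyltriphenylphosphonium bromide
Product: 9 (3R,5S,7Z)-1-(4-hydroxy-3-methoxyphenyl)dodec-7-ene-3,5-diol, via pentylidene ylide 8 (not isolated)
Conditions: 7 (4.5 equiv), NaHMDS (4.4 equiv), THF, 0 °C; then 6, −78 °C → rt; aq. NH4Cl
Reagents that add atoms: pentyltriphenylphosphonium bromide (compound 7, delivers C8–C12), CCCCC[P+](c1ccccc1)(c1ccccc1)c1ccccc1.[Br-]
Why: Wittig olefination of a lactol through its open hydroxy-aldehyde tautomer, as practised on unprotected 2-deoxy sugars, in which excess non-stabilised ylide first takes the three acidic protons, the resulting alkoxides disfavour β-elimination, the alkene geometry is irrelevant since it is hydrogenated next, and C3 and C5 are not touched.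

Step 4
Reactants: 9 (3R,5S,7Z)-1-(4-hydroxy-3-methoxyphenyl)dodec-7-ene-3,5-diol
Product: 10 (3R,5S)-1-(4-hydroxy-3-methoxyphenyl)dodecane-3,5-diol ([8]-gingerdiol, syn)
Conditions: H2 (1 atm), 10% Pd/C, EtOAc, rt
Reagents that add atoms: none
Why: Catalytic hydrogenation of an isolated disubstituted alkene, under which secondary alcohols, the phenol and the arene are inert and both stereocentres are left as they are.

Step 5
Reactants: 10 (3R,5S)-1-(4-hydroxy-3-methoxyphenyl)dodecane-3,5-diol
Product: 12 (3R,5S)-1-(4-hydroxy-3-methoxyphenyl)dodecane-3,5-diyl diacetate, via triacetate 11 (not isolated)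
Conditions: Ac2O (3.5 equiv), DMAP (5 mol%), pyridine, rt; then pyrrolidine (10 equiv), 0 °C, same flask
Reagents that add atoms: acetic anhydride, CC(=O)OC(C)=O
Why: DMAP-catalysed exhaustive acetylation followed by chemoselective aminolysis, in which the aryl acetate (phenoxide leaving group) is cleaved by a secondary amine far faster than the two secondary alkyl acetates, and no C–O bond at C3 or C5 is broken so that the configuration is retained.

Compound list
1 | (E)-coniferaldehyde, (2E)-3-(4-hydroxy-3-methoxyphenyl)prop-2-enal | O=C/C=C/c1ccc(O)c(OC)c1 | starting material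
2 | 3-(4-hydroxy-3-methoxyphenyl)propanal | O=CCCc1ccc(O)c(OC)c1 | intermediate
3 | acetaldehyde | CC=O | starting material
4 | (3R)-3-hydroxy-5-(4-hydroxy-3-methoxyphenyl)pentanal | O=CC[C@@H](CCc1ccc(O)c(OC)c1)O | intermediate
5 | (3R,5R)-3,5-dihydroxy-7-(4-hydroxy-3-methoxyphenyl)heptanal | O=CC[C@@H](C[C@@H](CCc1ccc(O)c(OC)c1)O)O | intermediate
6 | (4R,6R)-6-[2-(4-hydroxy-3-methoxyphenyl)ethyl]oxane-2,4-diol, 4-OH trans to the C6 side chain, anomeric mixture | OC1C[C@@H](C[C@@H](CCc2ccc(O)c(OC)c2)O1)O | intermediate
7 | pentyltriphenylphosphonium bromide | CCCCC[P+](c1ccccc1)(c1ccccc1)c1ccccc1.[Br-] | starting material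
8 | pentylidenetriphenylphosphorane | CCCCC=P(c1ccccc1)(c1ccccc1)c1ccccc1 | intermediate
9 | (3R,5S,7Z)-1-(4-hydroxy-3-methoxyphenyl)dodec-7-ene-3,5-diol | CCCC/C=C\C[C@@H](C[C@@H](CCc1ccc(O)c(OC)c1)O)O | intermediate
10 | (3R,5S)-1-(4-hydroxy-3-methoxyphenyl)dodecane-3,5-diol | CCCCCCC[C@@H](C[C@@H](CCc1ccc(O)c(OC)c1)O)O | intermediate
11 | (3R,5S)-1-(4-acetoxy-3-methoxyphenyl)dodecane-3,5-diyl diacetate | CCCCCCC[C@@H](C[C@@H](CCc1ccc(OC(C)=O)c(OC)c1)OC(C)=O)OC(C)=O | intermediate
12 | (3R,5S)-1-(4-hydroxy-3-methoxyphenyl)dodecane-3,5-diyl diacetate | CCCCCCC[C@@H](C[C@@H](CCc1ccc(O)c(OC)c1)OC(C)=O)OC(C)=O | target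

Total step count: 5. Longest linear sequence: 5 (from 1).

Steps most likely to fail

Step 2. The bulky, hydrophobic acceptor may turn over too slowly. Self-aldolisation of acetaldehyde and inactivation of the enzyme would then dominate, or the reaction would stall after the first addition.

The fallback sets out from 2 and comes back at 10, so steps 3 and 4 fall away. It sets the two centres one after the other by chemocatalysis.
- Roskamp homologation of 2 (ethyl diazoacetate, cat. SnCl2, CH2Cl2) should give ethyl 5-(4-hydroxy-3-methoxyphenyl)-3-oxopentanoate F1.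
- Noyori asymmetric hydrogenation (RuCl2[(R)-BINAP], H2, EtOH) should set the carbinol in ethyl (3R)-3-hydroxy-5-(4-hydroxy-3-methoxyphenyl)pentanoate F2.
- MeNH(OMe)·HCl with i-PrMgCl should convert it into (3R)-3-hydroxy-5-(4-hydroxy-3-methoxyphenyl)-N-methoxy-N-methylpentanamide F3.
- Excess n-heptylmagnesium bromide should give (3R)-3-hydroxy-1-(4-hydroxy-3-methoxyphenyl)dodecan-5-one F4.
- Narasaka–Prasad reduction (Et2BOMe, NaBH4, THF–MeOH, −78 °C) through the boron chelate should give the syn-diol 10.

Step 3. The open β-hydroxy aldehyde may undergo retro-aldol fragmentation or dehydration under the strongly basic ylide conditions. The ylide is also drained by three acidic protons.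

The fallback sets out from 6 and comes back at 10, so step 4 falls away. It inverts the polarity of C7 so that C7–C8 is made by alkylation instead of olefination.
- 1,3-Propanedithiol and BF3·OEt2 (CH2Cl2, 0 °C) should open the lactol to (2R,4R)-1-(1,3-dithian-2-yl)-6-(4-hydroxy-3-methoxyphenyl)hexane-2,4-diol F5.
- 2,2-Dimethoxypropane and PPTS should give the syn-acetonide 4-{2-[(4R,6R)-6-(1,3-dithian-2-ylmethyl)-2,2-dimethyl-1,3-dioxan-4-yl]ethyl}-2-methoxyphenol F6.
- Corey–Seebach lithiation (n-BuLi, 2.2 equiv, THF–HMPA) and alkylation with 1-iodopentane should give 4-{2-[(4R,6R)-2,2-dimethyl-6-[(2-pentyl-1,3-dithian-2-yl)methyl]-1,3-dioxan-4-yl]ethyl}-2-methoxyphenol F7.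
- Raney nickel in EtOH should desulfurise it to 4-{2-[(4R,6S)-6-heptyl-2,2-dimethyl-1,3-dioxan-4-yl]ethyl}-2-methoxyphenol F8.
- Aqueous acetic acid should release 10.

Step 5. The discrimination between aryl and alkyl acetates in one flask may be incomplete, with partial loss of a secondary acetate or incomplete cleavage of the phenolic one.

The fallback sets out from 10 and comes back at 12. It replaces differential lability with a phenol protecting group.
- BnBr and K2CO3 in acetone should alkylate only the phenol to give (3R,5S)-1-[4-(benzyloxy)-3-methoxyphenyl]dodecane-3,5-diol F9.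
- Ac2O, pyridine and DMAP should give (3R,5S)-1-[4-(benzyloxy)-3-methoxyphenyl]dodecane-3,5-diyl diacetate F10.
- Hydrogenolysis (H2, Pd/C, EtOAc) should give 12.

Further compounds
F1 | step 2 | ethyl 5-(4-hydroxy-3-methoxyphenyl)-3-oxopentanoate | CCOC(=O)CC(=O)CCc1ccc(O)c(OC)c1
F2 | step 2 | ethyl (3R)-3-hydroxy-5-(4-hydroxy-3-methoxyphenyl)pentanoate | CCOC(=O)C[C@@H](CCc1ccc(O)c(OC)c1)O
F3 | step 2 | (3R)-3-hydroxy-5-(4-hydroxy-3-methoxyphenyl)-N-methoxy-N-methylpentanamide | CON(C)C(=O)C[C@@H](CCc1ccc(O)c(OC)c1)O
F4 | step 2 | (3R)-3-hydroxy-1-(4-hydroxy-3-methoxyphenyl)dodecan-5-one | CCCCCCCC(=O)C[C@@H](CCc1ccc(O)c(OC)c1)O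
F5 | step 3 | (2R,4R)-1-(1,3-dithian-2-yl)-6-(4-hydroxy-3-methoxyphenyl)hexane-2,4-diol | C1CSC(SC1)C[C@@H](C[C@@H](CCc2ccc(O)c(OC)c2)O)O
F6 | step 3 | 4-{2-[(4R,6R)-6-(1,3-dithian-2-ylmethyl)-2,2-dimethyl-1,3-dioxan-4-yl]ethyl}-2-methoxyphenol | C1CSC(SC1)C[C@@H](C[C@@H](CCc2ccc(O)c(OC)c2)O3)OC3(C)C
F7 | step 3 | 4-{2-[(4R,6R)-2,2-dimethyl-6-[(2-pentyl-1,3-dithian-2-yl)methyl]-1,3-dioxan-4-yl]ethyl}-2-methoxyphenol | CCCCCC1(SCCCS1)C[C@@H](C[C@@H](CCc2ccc(O)c(OC)c2)O3)OC3(C)C
F8 | step 3 | 4-{2-[(4R,6S)-6-heptyl-2,2-dimethyl-1,3-dioxan-4-yl]ethyl}-2-methoxyphenol | CCCCCCC[C@@H](C[C@@H](CCc1ccc(O)c(OC)c1)O2)OC2(C)C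
F9 | step 5 | (3R,5S)-1-[4-(benzyloxy)-3-methoxyphenyl]dodecane-3,5-diol | CCCCCCC[C@@H](C[C@@H](CCc1ccc(OCc2ccccc2)c(OC)c1)O)O
F10 | step 5 | (3R,5S)-1-[4-(benzyloxy)-3-methoxyphenyl]dodecane-3,5-diyl diacetate | CCCCCCC[C@@H](C[C@@H](CCc1ccc(OCc2ccccc2)c(OC)c1)OC(C)=O)OC(C)=O
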